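**Plan** (core numbering: C1(CO2H)–C2(CO2H)–C3(aryl)–C4(CO2H)–C5H=C6–side chain)
Retrosynthesis removes the six benzyl groups first. It then cuts the C6–vinyl bond (Heck: alkenyl bromide 22 + danshensu acrylate 17). Last, it cuts C1–C2 and C4–C5 together, leaving a 3-arylglutarate (C2–C3–C4) and a three-carbon enal (C5–C6–C1).
Enabling feature: C2(CO2H)–C1–C6=C5 is a γ,δ-unsaturated acid, the retron of an ester-enolate Claisen shift, and C5 is bonded to C4, the α-carbon of the other glutarate carboxyl. C5 can therefore be the carbinol carbon of an aldol at C4. Its oxygen is acylated by the C2 arm (temporary oxan-2-one ring O–C(=O)–C2–C3–C4–C5) and passes to the C2 carboxyl in the [3,3] shift.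
Forward order: glutaric acid 4 → anhydride 5 → imide/phenyl ester 8, and separately bromo-enal 14. One flask then runs the aldol, closes the δ-lactone ring and contracts it by Ireland–Claisen shift to cyclohexene 20. Auxiliary removal, Heck coupling and global debenzylation follow.
Stereochemistry: C3 comes from auxiliary-based desymmetrisation of 5. C4 and the relay centre C5 come from a chelated (Z)-enolate syn aldol anti to the aryl group. C2 and C1 arise by chirality transfer from C5 through the boat transition state and the fixed (Z)-olefin of 14. The side-chain centre comes from (R)-danshensu.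

Key step: step 11

Assumption: (R)-danshensu 15 and the aqueous solution of 9 are bought. The sense of diastereoselection in step 4 is not relied on, because both C3 epimers are separable diastereomers.

Step 1
Reactants: 1 3,4-bis(benzyloxy)benzaldehyde; 2 ethyl acetoacetate (2 equiv)
Product: 3 diethyl 2,4-diacetyl-3-[3,4-bis(benzyloxy)phenyl]pentanedioate (diastereomer mixture)
Conditions: piperidine (cat.), EtOH, rt
Reagents that add atoms: none
Why: Knoevenagel condensation of 1 with 2 followed by Michael addition of a second molecule of 2 is the classical assembly of the 3-arylglutarate skeleton, and the stereocentres formed here are erased in step 2.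

Step 2
Reactants: 3 diethyl 2,4-diacetyl-3-[3,4-bis(benzyloxy)phenyl]pentanedioate
Product: 4 3-[3,4-bis(benzyloxy)phenyl]pentanedioic acid
Conditions: KOH, H2O/EtOH, reflux; then aq. HCl
Reagents that add atoms: potassium hydroxide, [K+].[OH-]
Why: Hot alkali effects retro-Claisen cleavage of both β-keto ester units and saponification of both esters, conditions to which aryl benzyl ethers are inert, and 4 has no stereocentre.

Step 3
Reactants: 4 3-[3,4-bis(benzyloxy)phenyl]pentanedioic acid
Product: 5 4-[3,4-bis(benzyloxy)phenyl]oxane-2,6-dione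
Conditions: Ac2O, 100 °C
Reagents that add atoms: none
Why: Anhydride exchange with acetic anhydride (dehydrative cyclisation) closes the strain-free six-membered glutaric anhydride and leaves the benzyl ethers untouched.

Step 4
Reactants: 5 4-[3,4-bis(benzyloxy)phenyl]oxane-2,6-dione; 6 (R)-4-benzyl-1,3-oxazolidin-2-one
Product: 7 (3S)-5-[(4R)-4-benzyl-2-oxo-1,3-oxazolidin-3-yl]-3-[3,4-bis(benzyloxy)phenyl]-5-oxopentanoic acid
Conditions: 6, n-BuLi, THF, −78 °C; then 5, −78 → 0 °C; aq. HCl; crystallisation or chromatography to remove the (3R) epimer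
Reagents that add atoms: none
Why: N-Acylation of the lithiated oxazolidinone by the prochiral anhydride (auxiliary-based desymmetrising ring opening, known for 3-substituted glutaric anhydrides) differentiates the two arms and turns the two possible C3 configurations into separable diastereomers, so the (3S) epimer is carried on as a single stereoisomer.

Step 5
Reactants: 7 (3S)-imide acid
Product: 8 phenyl (3S)-5-[(4R)-4-benzyl-2-oxo-1,3-oxazolidin-3-yl]-3-[3,4-bis(benzyloxy)phenyl]-5-oxopentanoate
Conditions: PhOH, EDC·HCl, DMAP (cat.), CH2Cl2, 0 °C → rt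
Reagents that add atoms: phenol, Oc1ccccc1
Why: Steglich-type carbodiimide esterification turns the free arm into an aryl ester, a good acyl donor with a weakly basic leaving group, without touching the imide or C3.

Step 6
Reactants: 9 2,2-dimethoxyacetaldehyde; 10 benzyl (triphenylphosphoranylidene)acetate
Product: 11 benzyl (2E)-4,4-dimethoxybut-2-enoate
Conditions: CH2Cl2, rt
Reagents that add atoms: none
Why: Wittig olefination with a stabilised ylide should give the (E)-enoate and tolerates the aqueous aldehyde solution.

Step 7
Reactants: 11 benzyl (2E)-4,4-dimethoxybut-2-enoate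
Product: 12 benzyl (2E)-4-oxobut-2-enoate
Conditions: Amberlyst-15, acetone/H2O, rt
Reagents that add atoms: water, O
Why: Acid-catalysed acetal hydrolysis frees the aldehyde under conditions too mild to cleave the benzyl ester or to isomerise the (E)-olefin.

Step 8
Reactants: 12 benzyl (2E)-4-oxobut-2-enoate
Product: 14 benzyl (2Z)-3-bromo-4-oxobut-2-enoate, via dibromide 13 (not isolated)
Conditions: Br2, CH2Cl2, 0 °C; then Et3N, 0 °C
Reagents that add atoms: bromine, BrBr
Why: Bromination followed by amine-induced dehydrobromination (the addition–elimination route to α-bromo enals) removes the more acidic proton α to the aldehyde, so bromine stays on C3, and the E1cB pathway should deliver the more stable isomer with formyl and ester groups trans.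

Step 9
Reactants: 15 (R)-danshensu
Product: 16 benzyl (2R)-3-[3,4-bis(benzyloxy)phenyl]-2-hydroxypropanoate
Conditions: BnBr (3.3 equiv), K2CO3, DMF, rt
Reagents that add atoms: benzyl bromide, BrCc1ccccc1
Why: Carbonate-mediated O-alkylation (Williamson ether synthesis and carboxylate alkylation) benzylates the two phenols and the acid but not the less acidic secondary alcohol, and the stereocentre is not involved.

Step 10
Reactants: 16 benzyl (2R)-3-[3,4-bis(benzyloxy)phenyl]-2-hydroxypropanoate
Product: 17 benzyl (2R)-2-(acryloyloxy)-3-[3,4-bis(benzyloxy)phenyl]propanoate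
Conditions: acryloyl chloride, Et3N, CH2Cl2, −20 → 0 °C
Reagents that add atoms: acryloyl chloride, C=CC(=O)Cl
Why: Acylation of the secondary alcohol with the acid chloride under amine base (Schotten–Baumann-type esterification) proceeds with retention because the C–O bond is not broken.

Step 11
Reactants: 8 imide phenyl ester; 14 benzyl (2Z)-3-bromo-4-oxobut-2-enoate
Product: 20 bromocyclohexene imide acid (1S,2R,3S,4S), via delta-lactone 18 (not isolated), via silyl ketene acetal 19 (not isolated)
Conditions: LiHMDS (1.05 equiv), THF, −78 °C; 14, −78 → −40 °C; TMSCl/Et3N, then LiHMDS (1.2 equiv), −78 °C → rt; toluene, 90 °C; 1 M HCl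
Reagents that add atoms: chlorotrimethylsilane, C[Si](C)(C)Cl (its silyl group is present only in 19 and is lost on work-up)
Why: Proposed new method: LiHMDS removes only the imide α-proton of 8 (far more acidic than the phenyl ester arm), the chelated (Z)-lithium enolate adds to the aldehyde of 14 through a closed Zimmerman–Traxler transition state (bond C4–C5), the alkoxide is captured at once by the phenyl ester to give lactone 18, and a second kinetic deprotonation at the lactone CH2 with in situ silylation gives ketene acetal 19, whose [3,3] shift forms C1–C2, breaks C5–O and leaves C5=C6. The closest known reaction types are the aldol–lactonisation that opens a Stobbe condensation and the Ireland–Claisen ring contraction of 6-alkenyl δ-lactones and 6-alkenyl-1,4-dioxan-2-ones; what is new is their union in one flask as a formal [3+3] annulation of a glutarate onto an enal. The temporary oxan-2-one ring closes by 6-exo-trig acyl substitution, and the cyclohexene closes in the sigmatropic shift itself, which in a six-membered lactone can only pass through a boat (bicyclo[2.2.2]-like) transition state. C4 is set by attack anti to the aryl group of C3 in the A(1,3)-minimised enolate conformer, a face the chelated (R)-auxiliary also leaves open; the relay centre C5 follows the (Z)-enolate syn rule (all-equatorial 4,5-trans-5,6-trans lactone); C2 is set by delivery of the alkenyl group on the lactone face on which it stands; and C1 is set by the fixed olefin geometry of 14, whose ester points outward in the boat and so ends cis to the C2 carboxyl. The step needs 1,2- rather than conjugate addition (lithium enolate, −78 °C, free aldehyde), lactonisation faster than retro-aldol or β-lactone formation (six-membered closure on an aryl ester that releases only weakly basic phenoxide), and deprotonation at C2 rather than at C4–H, whose removal would start E1cB loss of the carboxylate. This last selectivity is secured by the allylic strain that shields the α-proton of a branched N-acyl oxazolidinone, by the higher kinetic acidity of the lactone CH2, and by the internal TMSCl quench, which also forestalls 5-exo Michael closure of the free enolate onto the bromo-enoate.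

Step 12
Reactants: 20 bromocyclohexene imide acid
Product: 22 bromocyclohexene diacid 1-benzyl ester (1S,2R,3S,4S), via peroxy acid 21 (not isolated)
Conditions: LiOH, H2O2, THF/H2O, 0 °C; then Na2SO3; then aq. HCl
Reagents that add atoms: hydrogen peroxide, OO
Why: Hydroperoxide cleavage of the N-acyl oxazolidinone attacks the exocyclic carbonyl selectively, is too weakly basic to epimerise C4 or C1, leaves the benzyl ester intact, and cannot epoxidise the bromo-olefin, which is not conjugated to a carbonyl group.

Step 13
Reactants: 22 bromocyclohexene diacid 1-benzyl ester; 17 danshensu acrylate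
Product: 23 hexabenzyl-protected target (1R,2R,3S,4R; side chain E and R)
Conditions: Pd(OAc)2 (cat.), P(o-tol)3, Et3N, DMF, 80 °C
Reagents that add atoms: none
Why: Mizoroki–Heck vinylation of the alkenyl bromide with the acrylate (syn insertion, syn β-hydride elimination) should give the (E)-dienoate directly as the ester of the target, with the carboxylic acids travelling as ammonium salts and the five stereocentres untouched.

Step 14
Reactants: 23 hexabenzyl-protected target
Product: 24 target CNP0327643.1
Conditions: BCl3 (excess), pentamethylbenzene, CH2Cl2, −78 → 0 °C; aq. work-up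
Reagents that add atoms: none
Why: Lewis-acid debenzylation with BCl3 and pentamethylbenzene as a non-basic cation scavenger (Friedel–Crafts capture of the benzyl cation) removes the four aryl benzyl ethers and the two benzyl esters without hydrogen, so the diene, the secondary alkyl ester (whose carbinol carbon is deactivated by the adjacent carboxyl) and all stereocentres should survive.

**Compound list**
1 | 3,4-bis(benzyloxy)benzaldehyde | O=Cc1ccc(OCc2ccccc2)c(OCc2ccccc2)c1 | starting material
2 | ethyl acetoacetate | CCOC(=O)CC(C)=O | starting material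
3 | diethyl 2,4-diacetyl-3-[3,4-bis(benzyloxy)phenyl]pentanedioate (diastereomer mixture) | CCOC(=O)C(C(C)=O)C(c1ccc(OCc2ccccc2)c(OCc2ccccc2)c1)C(C(C)=O)C(=O)OCC | intermediate
4 | 3-[3,4-bis(benzyloxy)phenyl]pentanedioic acid | OC(=O)CC(CC(=O)O)c1ccc(OCc2ccccc2)c(OCc2ccccc2)c1 | intermediate
5 | 4-[3,4-bis(benzyloxy)phenyl]oxane-2,6-dione | O=C1CC(CC(=O)O1)c1ccc(OCc2ccccc2)c(OCc2ccccc2)c1 | intermediate
6 | (R)-4-benzyl-1,3-oxazolidin-2-one | O=C1N[C@H](Cc2ccccc2)CO1 | starting material
7 | (3S)-5-[(4R)-4-benzyl-2-oxo-1,3-oxazolidin-3-yl]-3-[3,4-bis(benzyloxy)phenyl]-5-oxopentanoic acid | O=C(C[C@H](c1ccc(OCc2ccccc2)c(OCc2ccccc2)c1)CC(=O)O)N1C(=O)OC[C@H]1Cc1ccccc1 | intermediate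
8 | phenyl (3S)-5-[(4R)-4-benzyl-2-oxo-1,3-oxazolidin-3-yl]-3-[3,4-bis(benzyloxy)phenyl]-5-oxopentanoate | O=C(C[C@H](c1ccc(OCc2ccccc2)c(OCc2ccccc2)c1)CC(=O)Oc1ccccc1)N1C(=O)OC[C@H]1Cc1ccccc1 | intermediate
9 | 2,2-dimethoxyacetaldehyde | COC(OC)C=O | starting material
10 | benzyl (triphenylphosphoranylidene)acetate | O=C(C=P(c1ccccc1)(c1ccccc1)c1ccccc1)OCc1ccccc1 | starting material
11 | benzyl (2E)-4,4-dimethoxybut-2-enoate | COC(OC)/C=C/C(=O)OCc1ccccc1 | intermediate
12 | benzyl (2E)-4-oxobut-2-enoate | O=C/C=C/C(=O)OCc1ccccc1 | intermediate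
13 | benzyl 2,3-dibromo-4-oxobutanoate (racemic anti adduct) | O=CC(Br)C(Br)C(=O)OCc1ccccc1 | intermediate
14 | benzyl (2Z)-3-bromo-4-oxobut-2-enoate (formyl trans to ester) | O=C/C(Br)=C/C(=O)OCc1ccccc1 | intermediate
15 | (R)-danshensu, (2R)-3-(3,4-dihydroxyphenyl)-2-hydroxypropanoic acid | O[C@H](Cc1ccc(O)c(O)c1)C(=O)O | starting material
16 | benzyl (2R)-3-[3,4-bis(benzyloxy)phenyl]-2-hydroxypropanoate | O[C@H](Cc1ccc(OCc2ccccc2)c(OCc2ccccc2)c1)C(=O)OCc1ccccc1 | intermediate
17 | benzyl (2R)-2-(acryloyloxy)-3-[3,4-bis(benzyloxy)phenyl]propanoate | C=CC(=O)O[C@H](Cc1ccc(OCc2ccccc2)c(OCc2ccccc2)c1)C(=O)OCc1ccccc1 | intermediate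
18 | (4R,5S,6S)-oxan-2-one with 4-aryl, 5-acyl-oxazolidinone and 6-[(Z)-1-bromo-2-(benzyloxycarbonyl)vinyl] groups, all trans | O=C1C[C@@H](c2ccc(OCc3ccccc3)c(OCc3ccccc3)c2)[C@H](C(=O)N2C(=O)OC[C@H]2Cc2ccccc2)[C@@H](/C(Br)=C/C(=O)OCc2ccccc2)O1 | intermediate
19 | trimethylsilyl ketene acetal of 18 (6-silyloxy-3,4-dihydro-2H-pyran) | C[Si](C)(C)OC1=C[C@@H](c2ccc(OCc3ccccc3)c(OCc3ccccc3)c2)[C@H](C(=O)N2C(=O)OC[C@H]2Cc2ccccc2)[C@@H](/C(Br)=C/C(=O)OCc2ccccc2)O1 | intermediate
20 | (1S,2R,3S,4S)-6-bromocyclohex-5-ene: C1 CO2Bn, C2 CO2H, C3 3,4-bis(benzyloxy)phenyl, C4 C(=O)-[(4R)-4-benzyl-2-oxo-oxazolidin-3-yl]; the three carbonyl groups cis, aryl trans to them | BrC1=C[C@@H](C(=O)N2C(=O)OC[C@H]2Cc2ccccc2)[C@H](c2ccc(OCc3ccccc3)c(OCc3ccccc3)c2)[C@@H](C(=O)O)[C@H]1C(=O)OCc1ccccc1 | intermediate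
21 | C4 peroxy acid corresponding to 22 | BrC1=C[C@@H](C(=O)OO)[C@H](c2ccc(OCc3ccccc3)c(OCc3ccccc3)c2)[C@@H](C(=O)O)[C@H]1C(=O)OCc1ccccc1 | intermediate
22 | (1S,2R,3S,4S)-6-bromo-3-[3,4-bis(benzyloxy)phenyl]cyclohex-5-ene-1,2,4-tricarboxylic acid 1-benzyl ester | BrC1=C[C@@H](C(=O)O)[C@H](c2ccc(OCc3ccccc3)c(OCc3ccccc3)c2)[C@@H](C(=O)O)[C@H]1C(=O)OCc1ccccc1 | intermediate
23 | hexabenzyl-protected target (core 1R,2R,3S,4R; E-dienoate; side-chain centre R) | O=C(/C=C/C1=C[C@@H](C(=O)O)[C@H](c2ccc(OCc3ccccc3)c(OCc3ccccc3)c2)[C@@H](C(=O)O)[C@H]1C(=O)OCc1ccccc1)O[C@H](Cc1ccc(OCc2ccccc2)c(OCc2ccccc2)c1)C(=O)OCc1ccccc1 | intermediate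
24 | CNP0327643.1 | O=C(/C=C/C1=C[C@@H](C(=O)O)[C@H](c2ccc(O)c(O)c2)[C@@H](C(=O)O)[C@H]1C(=O)O)O[C@H](Cc1ccc(O)c(O)c1)C(=O)O | target

Total step count: 14. Longest linear sequence: 9 steps (1, 2, 3, 4, 5, 11, 12, 13, 14).

**Steps most likely to fail**

Step 11. Several things may go wrong:
- The lithium aldol may show poor facial or syn/anti selectivity.
- Deprotonation at C4 may be followed by β-elimination of the carboxylate.
- The lactone enolate may close by conjugate addition onto the bromo-enoate.
- The sigmatropic shift may be sluggish because the allyl terminus carries an ester.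

The fallback gives up the domino and makes the two bonds in separate known reactions, with purification in between. It sets out from 8 and 14 and comes back at 20. The lithium enolate of 8 is transmetalated with ClTi(OiPr)3 and added to 14 (chelation-controlled syn aldol of an N-acyl oxazolidinone). This gives the hydroxy imide phenyl ester F1, which is freed from minor diastereomers. DMAP/Et3N closes lactone 18, now isolated. A separate Ireland–Claisen ring contraction (KHMDS, TBSCl, THF, −78 °C) gives the tert-butyldimethylsilyl ketene acetal F2. Heating F2 in toluene rearranges it to the silyl ester F3, and dilute acid converts F3 into 20.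

Step 14. Cleavage of the two benzyl esters may be incomplete, the liberated catechols may be benzylated by Friedel–Crafts reaction, or the Lewis acid may damage the dienoate ester. The fallback changes the order of events, so that no dienoate meets the Lewis acid and each deprotection concerns only three benzyl groups. It sets out from 22 and 17 and comes back at 24. BCl3/pentamethylbenzene converts 22 into the bromo triacid catechol F5 and 17 into the unprotected danshensu acrylate F6. A Heck coupling of F5 with F6 (Pd(OAc)2, P(o-tol)3, Et3N, degassed DMF) then gives 24 directly.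

Step 13. Oxidative addition and insertion may be slow at the hindered bromide, and hot amine may cause migration of the ring double bond or epimerisation at C4. The fallback replaces the C–H vinylation by a cross-coupling with a preformed vinyl metal under nearly neutral conditions. It sets out from 16 and 22 and comes back at 23. Compound 16 is esterified with (E)-3-(tributylstannyl)acrylic acid (DCC, DMAP) to the stannyl acrylate F4. A Stille coupling of F4 with 22 (Pd2(dba)3, AsPh3, CuI, DMF, rt to 50 °C) gives 23.

**Further compounds**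
F1 | step 11 | hydroxy imide phenyl ester (syn aldol adduct of 8 and 14) | O=C(Oc1ccccc1)C[C@@H](c1ccc(OCc2ccccc2)c(OCc2ccccc2)c1)[C@H](C(=O)N1C(=O)OC[C@H]1Cc1ccccc1)[C@H](O)/C(Br)=C/C(=O)OCc1ccccc1
F2 | step 11 | tert-butyldimethylsilyl ketene acetal of 18 | CC(C)(C)[Si](C)(C)OC1=C[C@@H](c2ccc(OCc3ccccc3)c(OCc3ccccc3)c2)[C@H](C(=O)N2C(=O)OC[C@H]2Cc2ccccc2)[C@@H](/C(Br)=C/C(=O)OCc2ccccc2)O1
F3 | step 11 | tert-butyldimethylsilyl ester of 20 | BrC1=C[C@@H](C(=O)N2C(=O)OC[C@H]2Cc2ccccc2)[C@H](c2ccc(OCc3ccccc3)c(OCc3ccccc3)c2)[C@@H](C(=O)O[Si](C)(C)C(C)(C)C)[C@H]1C(=O)OCc1ccccc1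
F4 | step 13 | benzyl (2R)-3-[3,4-bis(benzyloxy)phenyl]-2-{[(2E)-3-(tributylstannyl)prop-2-enoyl]oxy}propanoate | CCCC[Sn](CCCC)(CCCC)/C=C/C(=O)O[C@H](Cc1ccc(OCc2ccccc2)c(OCc2ccccc2)c1)C(=O)OCc1ccccc1
F5 | step 14 | (1S,2R,3S,4S)-6-bromo-3-(3,4-dihydroxyphenyl)cyclohex-5-ene-1,2,4-tricarboxylic acid | BrC1=C[C@@H](C(=O)O)[C@H](c2ccc(O)c(O)c2)[C@@H](C(=O)O)[C@H]1C(=O)O
F6 | step 14 | (2R)-2-(acryloyloxy)-3-(3,4-dihydroxyphenyl)propanoic acid | C=CC(=O)O[C@H](Cc1ccc(O)c(O)c1)C(=O)O
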